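(All constants were set for the occasion; the run is a simulation.)

The constant of step 1 is in reciprocal molar squared per second, so multiplying it by substrate, coupling partner and time leaves a pure number, and I reckoned these flasks in that number.

    substrate + coupling partner + by-product → product + 2 by-product (k1 = 8300 /M²/s)
    substrate + coupling partner → product + by-product (k2 = 0.40 /M/s)
    coupling partner + protic impurity → quenched reagent (k3 = 210 /M/s)

in all of them: protic impurity 0.100 mM

| charge | substrate | coupling partner | time | remark |
|---|---|---|---|---|
| alder | 5.0 mM (fed, over 50.0 s) | 5.50 mM | 50 s | all but substrate at the start; substrate goes in evenly over 50.0 s, the run ends at 50 s |
| ash | 5.0 mM | 5.50 mM (fed, over 50.0 s) | 50 s | a stirred flask in which coupling partner is dosed at a steady rate over 50.0 s without added volume, worked up at 50 s |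
| birch | 5.0 mM | 5.50 mM |  | one stirred flow tank at steady state, fed with the mixture as stated, mean residence time 50 s |
| larch | 5.0 mM | 5.50 mM | 50 s | everything together in a closed stirred flask, run for 50 s |

- the set-up with the highest amount of product at the outlet or at the end, in percent of the substrate put in ("none" if the first two lie within 2 percentage points) (alder / ash / birch / larch / none)
- amount of product at the outlet or at the end, in percent of the substrate put in, alder
- amount of product at the outlet or at the end, in percent of the substrate put in, ash
- amount of product at the outlet or at the end, in percent of the substrate put in, birch
- amount of product at the outlet or at the end, in percent of the substrate put in, larch

- the stated concentrations are those of everything mixed, before any reaction; amounts are the same in each set-up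
- the feed brings no volume worth counting
- run time (alder): 50 s

I built larch up one step at a time. In step 1 the natural logarithm of by-product rises by that pure number, which for the charges over the run is 11.4, but a multiple of no by-product is none. Step 2 supplies the seed: it acts like 0.0482 mM of by-product present from the start. Reaching half conversion therefore takes a count of 5.64, the logarithm of charge over seed plus one for the running down of both reagents.

Then I added step 3. In larch the protic impurity lasts about 0.866 s, far shorter than the run, so I took it off the partner. That gave the turnover count, the constant of step 1 times substrate, partner net of impurity, and time: 11.2. Past take-off I let substrate and partner run down together, so that one over the unreacted share of substrate rises by about one per unit of count, starting from 2 at half conversion. For larch this gives 86.8%.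

Dosing one reagent evenly, in alder or ash, holds that reagent on average at half its charge, so I took the count there as 5.60, half the count of larch and close to the 5.64 that half conversion takes. The same rule gave 49.0% for alder and 49.0% for ash. In birch, the steady tank, I set the count reckoned on outlet substrate, outlet partner and the residence time to one, which gives 72.7%. My order put larch first.

The forecast also chose larch, with 86.5% there, 73% for birch, 50% for alder and 47% for ash, reasoning that “putting everything in at once gives the highest substrate × partner product during the take-off”. Unlike my equal pair, it set ash behind alder.

The flask gave 86.5% for larch, 72.9% for birch, 48.9% for alder and 48.3% for ash. The neighbour of ash with 12 mM of substrate had a reckoned count of 13.4, more than the 5.72 reckoned for half conversion of its partner. In that neighbour the partner is the limiting reagent, and net of impurity it covers 45.0% of the substrate. That neighbour ended at 41.7% product, with 7.2% of its partner left.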